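**Strategy.** The polyene is cut at the C14–C15 single bond (carotenoid numbering), which links the methyl-bearing C13=C14 alkene to the unsubstituted C15=C15′ alkene. That bond is made last by a one-pot Zr-catalysed methylalumination of the terminal C13≡C14 alkyne of a C18 hydroxy dienediyne (actinol-derived ring), followed by Pd/Zn cross-coupling of the resulting (E)-alkenylalane with a C21 (E)-pentaenyl bromide ((R)-α-ionone-derived ε-ring). One operation installs the C13 methyl, fixes the 13E geometry, forms C14–C15 and delivers the unprotected carotenoid. The hindered C7≡C8 triple bond between the tetrasubstituted C5=C6 ring alkene and C9 should stay untouched, and the C3 hydroxyl rides as its aluminium alkoxide.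

Key step: step 13

Assumption: (R)-α-ionone and (4R,6R)-4-hydroxy-2,2,6-trimethylcyclohexanone (actinol) are taken as catalogue compounds in enantiopure form; positions are named by carotenoid numbering (C1–C6 hydroxylated ring, C7≡C8, chain to C15, primed numbers for the ε-ring half).

**Step 1**
Reactants: 1 acetylene
Product: 2 (E)-1-bromo-2-iodoethene
Conditions: HC≡CH bubbled into IBr, 48% aq HBr, 0 °C
Reagents that add atoms: iodine monobromide, IBr
Why: Electrophilic addition of I–Br to the alkyne runs through a bridged iodonium ion that bromide opens anti, which should give the E-1,2-dihaloethene (alkyne halogenation).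

**Step 2**
Reactants: 3 (R)-α-ionone
Product: 5 (6R)-6-[(1E)-but-1-en-3-yn-1-yl]-1,5,5-trimethylcyclohex-1-ene, via enol phosphate 4 (not isolated)
Conditions: LDA (1.05 equiv), THF, −78 °C; ClP(O)(OEt)2, −78 °C→rt; then LDA (2.3 equiv), THF, −78 °C→rt
Reagents that add atoms: none
Why: Kinetic deprotonation at the ketone CH3, O-phosphorylation and base-induced β-elimination of diethyl phosphate turn C(O)CH3 into C≡CH (enol phosphate elimination), leaving the C7′=C8′ geometry and the C6′ stereocentre as they are.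

**Step 3**
Reactants: 5 (6R)-6-[(1E)-but-1-en-3-yn-1-yl]-1,5,5-trimethylcyclohex-1-ene; 2 (E)-1-bromo-2-iodoethene
Product: 7 (6R)-6-[(1E,3E,5E)-6-bromo-3-methylhexa-1,3,5-trien-1-yl]-1,5,5-trimethylcyclohex-1-ene, via alkenylalane 6 (not isolated)
Conditions: Me3Al (2 equiv), Cp2ZrCl2 (0.25–1 equiv), ClCH2CH2Cl, 23 °C; volatiles off; then 2 (1.2 equiv), ZnCl2 (cocat.), Pd(PPh3)4 (3 mol %), THF, 0→23 °C, dark
Reagents that add atoms: trimethylaluminium, C[Al](C)C
Why: Zr-catalysed syn-methylalumination (Negishi carboalumination) puts CH3 on the internal and Al on the terminal alkyne carbon, and the Pd/Zn-catalysed Negishi coupling should then occur with retention only at the C–I bond of 2, which adds oxidatively much faster than C–Br.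

**Step 4**
Reactants: 7 (6R)-6-[(1E,3E,5E)-6-bromo-3-methylhexa-1,3,5-trien-1-yl]-1,5,5-trimethylcyclohex-1-ene
Product: 8 (6R)-1,5,5-trimethyl-6-[(1E,3E,5E)-3-methylocta-1,3,5-trien-7-yn-1-yl]cyclohex-1-ene
Conditions: HC≡CMgBr (1.5 equiv), ZnBr2 (1.5 equiv), THF, 0 °C; then 7, Pd(PPh3)4 (5 mol %), THF, 23–40 °C
Reagents that add atoms: ethynylmagnesium bromide, C#C[Mg]Br
Why: Negishi alkynylation: the zinc acetylide formed in the flask couples with the alkenyl bromide with retention of the E geometry and gives the terminal alkyne directly.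

**Step 5**
Reactants: 8 (6R)-1,5,5-trimethyl-6-[(1E,3E,5E)-3-methylocta-1,3,5-trien-7-yn-1-yl]cyclohex-1-ene; 2 (E)-1-bromo-2-iodoethene
Product: 10 (6R)-6-[(1E,3E,5E,7E,9E)-10-bromo-3,7-dimethyldeca-1,3,5,7,9-pentaen-1-yl]-1,5,5-trimethylcyclohex-1-ene, via alkenylalane 9 (not isolated)
Conditions: Me3Al (2 equiv), Cp2ZrCl2 (0.25–1 equiv), ClCH2CH2Cl, 23 °C; volatiles off; then 2 (1.2 equiv), ZnCl2 (cocat.), Pd(PPh3)4 (3 mol %), THF, 0→23 °C, dark
Reagents that add atoms: trimethylaluminium, C[Al](C)C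
Why: Same tandem carboalumination/Negishi coupling as in step 3: syn-addition fixes the 13′E trisubstituted alkene and the iodide of 2 reacts selectively, so the C15 bromide is kept for the final union.

**Step 6**
Reactants: 11 3-bromo-1-(trimethylsilyl)prop-1-yne
Product: 12 diethyl [3-(trimethylsilyl)prop-2-yn-1-yl]phosphonate
Conditions: P(OEt)3 (1.2 equiv), neat, 110 °C, EtBr distilled off
Reagents that add atoms: triethyl phosphite, CCOP(OCC)OCC
Why: Michaelis–Arbuzov reaction (SN2 attack of phosphorus on the propargylic bromide, then dealkylation by bromide); the silyl cap disfavours SN2′ allene formation.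

**Step 7**
Reactants: 13 (E)-3-methylpent-2-en-4-yn-1-ol
Product: 14 (E)-3-methylpent-2-en-4-ynal
Conditions: activated MnO2 (15 equiv), CH2Cl2, 23 °C, dark; used as a concentrated solution
Reagents that add atoms: none
Why: Activated MnO2 oxidises the allylic alcohol to the enal without touching the alkyne or the alkene geometry (allylic oxidation).

**Step 8**
Reactants: 12 diethyl [3-(trimethylsilyl)prop-2-yn-1-yl]phosphonate; 14 (E)-3-methylpent-2-en-4-ynal
Product: 15 trimethyl[(3E,5E)-6-methylocta-3,5-dien-1,7-diyn-1-yl]silane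
Conditions: 12, NaHMDS, THF, −78 °C; then 14, −78→0 °C
Reagents that add atoms: none
Why: Horner–Wadsworth–Emmons olefination of the stabilised propargylic phosphonate anion, which is too weakly basic to deprotonate the terminal alkyne of 14, should give the E-enyne through reversible addition and elimination via the anti-oxaphosphetane.

**Step 9**
Reactants: 16 (4R,6R)-4-hydroxy-2,2,6-trimethylcyclohexan-1-one
Product: 17 (4R,6R)-4-[(tert-butyldimethylsilyl)oxy]-2,2,6-trimethylcyclohexan-1-one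
Conditions: TBSCl, imidazole, DMF, 23 °C
Reagents that add atoms: tert-butyldimethylsilyl chloride, CC(C)(C)[Si](C)(C)Cl
Why: Standard silylation of the secondary alcohol protects O3 for the enolate chemistry without touching the stereocentres.

**Step 10**
Reactants: 17 (4R,6R)-4-[(tert-butyldimethylsilyl)oxy]-2,2,6-trimethylcyclohexan-1-one
Product: 18 (4R)-4-[(tert-butyldimethylsilyl)oxy]-2,6,6-trimethylcyclohex-1-en-1-yl trifluoromethanesulfonate
Conditions: LDA (1.2 equiv), THF, −78→0 °C; PhNTf2, 0→23 °C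
Reagents that add atoms: N-phenylbis(trifluoromethanesulfonimide), O=S(=O)(N(c1ccccc1)S(=O)(=O)C(F)(F)F)C(F)(F)F
Why: Only C6 carries an α-hydrogen (C2 is quaternary), so a single tetrasubstituted enolate forms and is O-triflated (enol triflate formation); the C6 stereocentre is erased on purpose and the carbinol centre is retained.

**Step 11**
Reactants: 18 (4R)-4-[(tert-butyldimethylsilyl)oxy]-2,6,6-trimethylcyclohex-1-en-1-yl trifluoromethanesulfonate; 15 trimethyl[(3E,5E)-6-methylocta-3,5-dien-1,7-diyn-1-yl]silane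
Product: 19 tert-butyldimethyl({(1R)-3,5,5-trimethyl-4-[(3E,5E)-3-methyl-8-(trimethylsilyl)octa-3,5-dien-1,7-diyn-1-yl]cyclohex-3-en-1-yl}oxy)silane
Conditions: Pd(PPh3)4 (5 mol %), CuI (10 mol %), i-Pr2NH, DMF, 23–45 °C, degassed
Reagents that add atoms: none
Why: Sonogashira coupling of the enol triflate with the free alkyne terminus of 15 forms the C6–C7 bond; the silyl-capped alkyne and both alkene geometries are inert to Pd/Cu/amine.

**Step 12**
Reactants: 19 tert-butyldimethyl({(1R)-3,5,5-trimethyl-4-[(3E,5E)-3-methyl-8-(trimethylsilyl)octa-3,5-dien-1,7-diyn-1-yl]cyclohex-3-en-1-yl}oxy)silane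
Product: 20 (1R)-3,5,5-trimethyl-4-[(3E,5E)-3-methylocta-3,5-dien-1,7-diyn-1-yl]cyclohex-3-en-1-ol
Conditions: TBAF (2.5 equiv), THF, 0→23 °C, dark
Reagents that add atoms: none
Why: Fluoride cleaves the C(sp)–Si and the O–Si bond in one operation (desilylation), freeing the terminal alkyne and the C3 hydroxyl without touching stereochemistry.

**Step 13**
Reactants: 20 (1R)-3,5,5-trimethyl-4-[(3E,5E)-3-methylocta-3,5-dien-1,7-diyn-1-yl]cyclohex-3-en-1-ol; 10 (6R)-6-[(1E,3E,5E,7E,9E)-10-bromo-3,7-dimethyldeca-1,3,5,7,9-pentaen-1-yl]-1,5,5-trimethylcyclohex-1-ene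
Product: 22 (3R,6′R)-7,8-didehydro-β,ε-caroten-3-ol (all-E), via alkenylalane alkoxide 21 (not isolated)
Conditions: Me3Al (3.5 equiv), Cp2ZrCl2 (1 equiv), ClCH2CH2Cl, 0→23 °C; volatiles off; then 10 (1.0 equiv), ZnCl2 (cocat.), Pd2(dba)3 (2.5 mol %), P(2-furyl)3 (10 mol %), THF–DMF, 23 °C, dark; aq. Rochelle salt
Reagents that add atoms: trimethylaluminium, C[Al](C)C
Why: The first equivalent of Me3Al turns the C3 hydroxyl into its O–AlMe2 alkoxide, and the Zr-activated Me–Al reagent then adds syn across the terminal C13≡C14 bond with CH3 to the internal C13 and Al to C14, so the (13E)-alkenylalane 21 should form. Al→Zn→Pd transmetalation, oxidative addition of the C15–Br bond of 10 and reductive elimination then form C14–C15 with retention of both alkene geometries. The closest known reaction type is the tandem Zr-catalysed carboalumination/Pd–Zn cross-coupling (Negishi coupling) of terminal polyenynes with alkenyl halides. No ring is closed and no stereocentre is created; C3 and C6′ are remote and untouched, and the 13E and 15E geometries follow from syn-addition and stereoretentive coupling. The step needs regio- and chemoselectivity for the terminal alkyne: Al goes to the unhindered terminus, and the internal C7≡C8 bond is shielded by the tetrasubstituted C5=C6 ring alkene with the C1 gem-dimethyl group and by the C9 methyl, while internal alkynes are in any case methylaluminated much more slowly.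

**Compound list**
1 | acetylene | C#C | starting material
2 | (E)-1-bromo-2-iodoethene | Br/C=C/I | intermediate
3 | (R)-α-ionone, (3E)-4-[(1R)-2,6,6-trimethylcyclohex-2-en-1-yl]but-3-en-2-one | CC1=CCCC(C)(C)[C@H]1/C=C/C(C)=O | starting material
4 | diethyl (3E)-4-[(1R)-2,6,6-trimethylcyclohex-2-en-1-yl]buta-1,3-dien-2-yl phosphate | CC1=CCCC(C)(C)[C@H]1/C=C/C(=C)OP(=O)(OCC)OCC | intermediate (not isolated)
5 | (6R)-6-[(1E)-but-1-en-3-yn-1-yl]-1,5,5-trimethylcyclohex-1-ene | CC1=CCCC(C)(C)[C@H]1/C=C/C#C | intermediate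
6 | dimethyl{(1E,3E)-2-methyl-4-[(1R)-2,6,6-trimethylcyclohex-2-en-1-yl]buta-1,3-dien-1-yl}alane | CC1=CCCC(C)(C)[C@H]1/C=C/C(C)=C/[Al](C)C | intermediate (not isolated)
7 | (6R)-6-[(1E,3E,5E)-6-bromo-3-methylhexa-1,3,5-trien-1-yl]-1,5,5-trimethylcyclohex-1-ene | CC1=CCCC(C)(C)[C@H]1/C=C/C(C)=C/C=C/Br | intermediate
8 | (6R)-1,5,5-trimethyl-6-[(1E,3E,5E)-3-methylocta-1,3,5-trien-7-yn-1-yl]cyclohex-1-ene | CC1=CCCC(C)(C)[C@H]1/C=C/C(C)=C/C=C/C#C | intermediate
9 | {(1E,3E,5E,7E)-2,6-dimethyl-8-[(1R)-2,6,6-trimethylcyclohex-2-en-1-yl]octa-1,3,5,7-tetraen-1-yl}dimethylalane | CC1=CCCC(C)(C)[C@H]1/C=C/C(C)=C/C=C/C(C)=C/[Al](C)C | intermediate (not isolated)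
10 | (6R)-6-[(1E,3E,5E,7E,9E)-10-bromo-3,7-dimethyldeca-1,3,5,7,9-pentaen-1-yl]-1,5,5-trimethylcyclohex-1-ene | CC1=CCCC(C)(C)[C@H]1/C=C/C(C)=C/C=C/C(C)=C/C=C/Br | intermediate
11 | 3-bromo-1-(trimethylsilyl)prop-1-yne | C[Si](C)(C)C#CCBr | starting material
12 | diethyl [3-(trimethylsilyl)prop-2-yn-1-yl]phosphonate | CCOP(=O)(OCC)CC#C[Si](C)(C)C | intermediate
13 | (E)-3-methylpent-2-en-4-yn-1-ol | C#C/C(C)=C/CO | starting material
14 | (E)-3-methylpent-2-en-4-ynal | C#C/C(C)=C/C=O | intermediate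
15 | trimethyl[(3E,5E)-6-methylocta-3,5-dien-1,7-diyn-1-yl]silane | C#C/C(C)=C/C=C/C#C[Si](C)(C)C | intermediate
16 | (4R,6R)-4-hydroxy-2,2,6-trimethylcyclohexan-1-one (actinol, trans) | C[C@@H]1C[C@@H](O)CC(C)(C)C1=O | starting material
17 | (4R,6R)-4-[(tert-butyldimethylsilyl)oxy]-2,2,6-trimethylcyclohexan-1-one | C[C@@H]1C[C@@H](O[Si](C)(C)C(C)(C)C)CC(C)(C)C1=O | intermediate
18 | (4R)-4-[(tert-butyldimethylsilyl)oxy]-2,6,6-trimethylcyclohex-1-en-1-yl trifluoromethanesulfonate | FC(F)(F)S(=O)(=O)OC1=C(C)C[C@@H](O[Si](C)(C)C(C)(C)C)CC1(C)C | intermediate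
19 | tert-butyldimethyl({(1R)-3,5,5-trimethyl-4-[(3E,5E)-3-methyl-8-(trimethylsilyl)octa-3,5-dien-1,7-diyn-1-yl]cyclohex-3-en-1-yl}oxy)silane | C[Si](C)(C)C#C/C=C/C=C(\C)C#CC1=C(C)C[C@@H](O[Si](C)(C)C(C)(C)C)CC1(C)C | intermediate
20 | (1R)-3,5,5-trimethyl-4-[(3E,5E)-3-methylocta-3,5-dien-1,7-diyn-1-yl]cyclohex-3-en-1-ol | C#C/C=C/C=C(\C)C#CC1=C(C)C[C@@H](O)CC1(C)C | intermediate
21 | (13E)-alkenyl(dimethyl)alane of 20 after methylalumination, C3–O–AlMe2 alkoxide | C[Al](C)/C=C(C)/C=C/C=C(\C)C#CC1=C(C)C[C@@H](O[Al](C)C)CC1(C)C | intermediate (not isolated)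
22 | (3R,6′R)-7,8-didehydro-β,ε-caroten-3-ol (all-E; crocoxanthin) | CC1=CCCC(C)(C)[C@H]1/C=C/C(C)=C/C=C/C(C)=C/C=C/C=C(C)/C=C/C=C(\C)C#CC1=C(C)C[C@@H](O)CC1(C)C | target

**Step count.** Total: 13 steps. Longest linear sequence: 5 steps (3→5→7→8→10→22, steps 2, 3, 4, 5, 13; equally 16→17→18→19→20→22, steps 9–13).

**Steps most likely to fail**

1. Step 13. The methylalumination may not discriminate fully between the terminal C13≡C14 and the internal C7≡C8 triple bond, C–H alumination of the terminal alkyne may compete, and the alane/polyenyl bromide coupling may be eroded by homocoupling or E/Z scrambling. The fallback sets out from 18 and 10 and comes back at 22; it forms the same C14–C15 bond by a Stille coupling and avoids any carbometalation on the polyenyne. Sonogashira coupling of 18 with 13 should give (2E)-5-{(4R)-4-[(tert-butyldimethylsilyl)oxy]-2,6,6-trimethylcyclohex-1-en-1-yl}-3-methylpent-2-en-4-yn-1-ol F1. Appel bromination (CBr4, PPh3) gives the corresponding C15 allylic bromide F2, and Arbuzov reaction with P(OEt)3 the C15 diethyl allylphosphonate F3. Separately, propargyl alcohol is converted by Zr-catalysed methylalumination and iodinolysis into (E)-3-iodo-2-methylprop-2-en-1-ol F4, which MnO2 oxidises to (E)-3-iodo-2-methylacrylaldehyde F5. HWE olefination of F3 with F5 (NaHMDS, THF, −78 °C) should give the TBS-protected C19 (13E)-alkenyl iodide F6. Bromide 10 is converted by Br/Li exchange (t-BuLi, −78 °C) and Bu3SnCl into the C21 pentaenyl tributylstannane F7. Stille coupling of F6 with F7 (Pd2(dba)3, AsPh3, NMP, 23–40 °C) gives the TBS ether of the target F8, and TBAF in THF releases 22.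

2. Step 2. Excess LDA may erode the configuration at the doubly allylic C6′–H or move the ring double bond into conjugation. The fallback sets out from 3 and comes back at 8 (steps 2–4 drop out) and uses carbonyl olefination with only weakly basic stabilised anions. HWE reaction of 3 with diethyl cyanomethylphosphonate (NaH, THF) should give, after separation of the 9′Z isomer, (2E,4E)-3-methyl-5-[(1R)-2,6,6-trimethylcyclohex-2-en-1-yl]penta-2,4-dienenitrile F9. DIBAL-H reduction and hydrolysis give (2E,4E)-3-methyl-5-[(1R)-2,6,6-trimethylcyclohex-2-en-1-yl]penta-2,4-dienal F10. HWE olefination with 12 (NaHMDS, THF, −78 °C) gives the C-silylated tetraenyne F11, and K2CO3/MeOH removes the silyl group to give 8.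

3. Step 11. Oxidative addition and transmetalation at the hindered tetrasubstituted enol triflate may be slow enough that oxidative dimerisation and decomposition of the dienediyne 15 take over. The fallback sets out from 17 (with 15) and comes back at 19; it makes the C6–C7 bond by carbonyl addition instead of cross-coupling. Lithiation of 15 (LiHMDS, THF, −78 °C) and addition to ketone 17 should give the tertiary propargylic alcohol F12 (either carbinol epimer is usable). Dehydration with Martin sulfurane (or POCl3/pyridine) can only use the single β-hydrogen at C5 and so should give the tetrasubstituted C5=C6 alkene of 19.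

**Further compounds**
F1 | step 13 | (2E)-5-{(4R)-4-[(tert-butyldimethylsilyl)oxy]-2,6,6-trimethylcyclohex-1-en-1-yl}-3-methylpent-2-en-4-yn-1-ol | OC/C=C(\C)C#CC1=C(C)C[C@@H](O[Si](C)(C)C(C)(C)C)CC1(C)C
F2 | step 13 | {[(1R)-4-[(3E)-5-bromo-3-methylpent-3-en-1-yn-1-yl]-3,5,5-trimethylcyclohex-3-en-1-yl]oxy}(tert-butyl)dimethylsilane | BrC/C=C(\C)C#CC1=C(C)C[C@@H](O[Si](C)(C)C(C)(C)C)CC1(C)C
F3 | step 13 | diethyl [(2E)-5-{(4R)-4-[(tert-butyldimethylsilyl)oxy]-2,6,6-trimethylcyclohex-1-en-1-yl}-3-methylpent-2-en-4-yn-1-yl]phosphonate | CCOP(=O)(OCC)C/C=C(\C)C#CC1=C(C)C[C@@H](O[Si](C)(C)C(C)(C)C)CC1(C)C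
F4 | step 13 | (E)-3-iodo-2-methylprop-2-en-1-ol | OC/C(C)=C/I
F5 | step 13 | (E)-3-iodo-2-methylacrylaldehyde | O=C/C(C)=C/I
F6 | step 13 | tert-butyl({(1R)-4-[(3E,5E,7E)-8-iodo-3,7-dimethylocta-3,5,7-trien-1-yn-1-yl]-3,5,5-trimethylcyclohex-3-en-1-yl}oxy)dimethylsilane | I/C=C(C)/C=C/C=C(\C)C#CC1=C(C)C[C@@H](O[Si](C)(C)C(C)(C)C)CC1(C)C
F7 | step 13 | tributyl{(1E,3E,5E,7E,9E)-4,8-dimethyl-10-[(1R)-2,6,6-trimethylcyclohex-2-en-1-yl]deca-1,3,5,7,9-pentaen-1-yl}stannane | CC1=CCCC(C)(C)[C@H]1/C=C/C(C)=C/C=C/C(C)=C/C=C/[Sn](CCCC)(CCCC)CCCC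
F8 | step 13 | (3R,6′R)-3-[(tert-butyldimethylsilyl)oxy]-7,8-didehydro-β,ε-carotene (all-E) | CC1=CCCC(C)(C)[C@H]1/C=C/C(C)=C/C=C/C(C)=C/C=C/C=C(C)/C=C/C=C(\C)C#CC1=C(C)C[C@@H](O[Si](C)(C)C(C)(C)C)CC1(C)C
F9 | step 2 | (2E,4E)-3-methyl-5-[(1R)-2,6,6-trimethylcyclohex-2-en-1-yl]penta-2,4-dienenitrile | CC1=CCCC(C)(C)[C@H]1/C=C/C(C)=C/C#N
F10 | step 2 | (2E,4E)-3-methyl-5-[(1R)-2,6,6-trimethylcyclohex-2-en-1-yl]penta-2,4-dienal | CC1=CCCC(C)(C)[C@H]1/C=C/C(C)=C/C=O
F11 | step 2 | trimethyl{(3E,5E,7E)-6-methyl-8-[(1R)-2,6,6-trimethylcyclohex-2-en-1-yl]octa-3,5,7-trien-1-yn-1-yl}silane | CC1=CCCC(C)(C)[C@H]1/C=C/C(C)=C/C=C/C#C[Si](C)(C)C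
F12 | step 11 | (4R,6R)-4-[(tert-butyldimethylsilyl)oxy]-2,2,6-trimethyl-1-[(3E,5E)-3-methyl-8-(trimethylsilyl)octa-3,5-dien-1,7-diyn-1-yl]cyclohexan-1-ol (carbinol epimers) | C[Si](C)(C)C#C/C=C/C=C(\C)C#CC1(O)[C@H](C)C[C@@H](O[Si](C)(C)C(C)(C)C)CC1(C)C
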